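**Plan**

1. Retrosynthesis: the C6 acetate and C7 3-methylbutanoate go back to a ring B 6,8-diene; the side chain is cut at C13=C14 (HWE) and at C9–C11 (B-alkyl Suzuki on a C9 dienyl triflate); ring A is cut at C1–C2 and C3–C4; C10–C1 and C10–C20 lead back to (R)-carvone.
2. Forward: ring B is the carvone ring; ring A is annulated onto it in one flask (C3–C4 by radical addition, then ring closure at C1=C2 by intramolecular Wittig reaction) and the new alkene is hydrogenated; the side chain and then the ring B oxygens follow.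
3. Enabling feature: ring A is bare, but its gem-dimethyl carbon C4 is a latent tertiary radical (the isopropenyl group of carvone) and C1 is a one-carbon branch on quaternary C10 (a latent aldehyde). The missing C2–C3 unit can therefore be a vinylphosphonium salt that first accepts the C4 radical and then olefinates C1.
4. Stereochemistry: C5 is the carvone stereocentre; C10 comes from enolate hydroxymethylation anti to the isopropenyl group; C7 from OsO4 on the α face; C6 from α-face hydride addition to a 6-ketone; 13E from the HWE step.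

Key step: step 4

Remark on the chemistry: labdane numbering is used for the atoms (ring A = C1–C5 and C10, ring B = C5–C10); compound 2 is carried as its C6 epimer mixture because that centre is made planar again in step 2.

**Route**

Step 1
Reactants: 1 (R)-(−)-carvone
Product: 2 (5R)-2,6-dimethyl-5-(prop-1-en-2-yl)cyclohex-2-en-1-one (6-methylcarvone, both C6 epimers)
Conditions: LiN(iPr)2, THF, −78 °C; MeI, −78 → 0 °C
Reagents that add atoms: iodomethane, CI
Why: Kinetic α′-enolate alkylation, in which LiN(iPr)2 removes the C6 proton of carvone (the future C10) faster than a γ proton and the enolate is methylated by SN2; the new centre is not controlled because it becomes planar again in step 2.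

Step 2
Reactants: 2 (5R)-2,6-dimethyl-5-(prop-1-en-2-yl)cyclohex-2-en-1-one
Product: 3 (5S,6R)-6-(hydroxymethyl)-2,6-dimethyl-5-(prop-1-en-2-yl)cyclohex-2-en-1-one (hydroxymethyl trans to isopropenyl)
Conditions: LiN(iPr)2, THF, −78 °C; CH2O (gas from cracked paraformaldehyde), −78 °C; AcOH quench at −78 °C
Reagents that add atoms: formaldehyde, C=O
Why: Aldol addition of the regenerated α′-enolate to formaldehyde (enolate hydroxymethylation), in which the neighbouring isopropenyl group is pushed pseudo-axial by allylic strain with the enolate methyl so that formaldehyde enters on the opposite face, placing the one-carbon arm (C1) trans to the isopropenyl group and setting C10.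

Step 3
Reactants: 3 (5S,6R)-6-(hydroxymethyl)-2,6-dimethyl-5-(prop-1-en-2-yl)cyclohex-2-en-1-one
Product: 4 (1R,6S)-1,3-dimethyl-2-oxo-6-(prop-1-en-2-yl)cyclohex-3-ene-1-carbaldehyde
Conditions: Dess–Martin periodinane, CH2Cl2, 0 °C → rt
Reagents that add atoms: none
Why: Dess–Martin oxidation of the neopentyl primary alcohol under neutral conditions; the β-keto aldehyde cannot enolise between its carbonyls (quaternary C10), so neither stereocentre is at risk.

Step 4
Reactants: 4 (1R,6S)-1,3-dimethyl-2-oxo-6-(prop-1-en-2-yl)cyclohex-3-ene-1-carbaldehyde; 5 triphenyl(vinyl)phosphonium bromide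
Product: 7 (4aS,8aS)-2,5,5,8a-tetramethyl-4a,5,6,8a-tetrahydronaphthalen-1(4H)-one, via phosphonium bromide 6 (not isolated)
Conditions: Fe(acac)3, PhSiH3, EtOH, 60 °C; evaporate; KN(SiMe3)2, THF, −78 → 0 °C
Reagents that add atoms: none
Why: Proposed new method: the iron hydride made from Fe(acac)3 and PhSiH3 transfers a hydrogen atom to the electron-rich 1,1-disubstituted alkene of 4 to give the tertiary radical at C4, which adds to the unsubstituted carbon of the vinylphosphonium cation 5 (polarity-matched Giese addition that forms C3–C4 and makes C4 quaternary); the α-phosphonio radical is then reduced and protonated to the alkylphosphonium salt 6, and KN(SiMe3)2 converts 6 into the non-stabilised ylide at C2, which olefinates the C1 aldehyde. The closest known reaction types are the iron-mediated hydrogen-atom-transfer reductive coupling of unactivated alkenes with acrylates, enones and vinyl sulfones (including its radical–polar crossover annulations that end in an aldol step), photoredox radical additions to vinylphosphonium salts followed by Wittig olefination, and Schweizer-type annulations in which a nucleophile adds to a vinylphosphonium salt before an intramolecular Wittig reaction; new here is the vinylphosphonium salt as acceptor under hydrogen-atom-transfer conditions. Ring A is closed by intramolecular Wittig olefination, that is 6-exo-trig attack of the ylide carbon C2 on the C1 carbonyl followed by collapse of the oxaphosphetane, which forms the C1=C2 bond as a cis alkene within the six-membered ring. No new stereocentre arises (C4 carries two methyls, C1 and C2 become sp2), and the trans ring fusion follows from the trans arrangement of the C5 and C10 arms fixed in step 2. The step needs chemoselective hydrogen-atom transfer to the isopropenyl group over the conjugated trisubstituted enone alkene, which the electron demand of the iron hydride secures, and radical addition faster than radical quenching, which the cationic acceptor and its charge repulsion against oligomerisation favour. It also needs olefination of the aldehyde in preference to the C9 ketone and no deformylation of the β-keto aldehyde, which the far higher reactivity of the aldehyde and the non-nucleophilic amide base secure.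

Step 5
Reactants: 7 (4aS,8aS)-2,5,5,8a-tetramethyl-4a,5,6,8a-tetrahydronaphthalen-1(4H)-one
Product: 8 (4aS,8aS)-2,5,5,8a-tetramethyl-4a,5,6,7,8,8a-hexahydronaphthalen-1(4H)-one
Conditions: H2 (1 atm), RhCl(PPh3)3 (cat.), benzene, rt
Reagents that add atoms: none
Why: Homogeneous hydrogenation with RhCl(PPh3)3 reduces the unconjugated cis-disubstituted C1=C2 alkene and leaves the conjugated trisubstituted enone alkene, which this catalyst reduces far more slowly.

Step 6
Reactants: 8 (4aS,8aS)-2,5,5,8a-tetramethyl-4a,5,6,7,8,8a-hexahydronaphthalen-1(4H)-one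
Product: 9 (4aS,8aS)-2,5,5,8a-tetramethyl-4a,5,6,7,8,8a-hexahydronaphthalen-1-yl trifluoromethanesulfonate
Conditions: Tf2O, 2,6-di-tert-butyl-4-methylpyridine, CH2Cl2, 0 °C → rt
Reagents that add atoms: trifluoromethanesulfonic anhydride, O=S(=O)(OS(=O)(=O)C(F)(F)F)C(F)(F)F
Why: Dienyl triflate formation, in which O-sulfonylation of the enone is followed by loss of a γ proton from C6, the only enolisable position because C10 is quaternary, to give the linear 2-triflyloxy-1,3-diene as is known for steroidal enones.

Step 7
Reactants: 9 (4aS,8aS)-2,5,5,8a-tetramethyl-4a,5,6,7,8,8a-hexahydronaphthalen-1-yl trifluoromethanesulfonate; 10 2-methyl-2-vinyl-1,3-dioxolane; 11 9-borabicyclo[3.3.1]nonane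
Product: 13 2-methyl-2-{2-[(4aS,8aS)-2,5,5,8a-tetramethyl-4a,5,6,7,8,8a-hexahydronaphthalen-1-yl]ethyl}-1,3-dioxolane, via alkylborane 12 (not isolated)
Conditions: 10, 11, THF, 0 °C → rt; then 9, PdCl2(dppf) (cat.), AsPh3, Cs2CO3, DMF/H2O, 50 °C
Reagents that add atoms: none
Why: B-alkyl Suzuki–Miyaura coupling, in which 9-BBN adds to the terminal alkene of 10 in the anti-Markovnikov sense and the primary alkylborane transfers its alkyl group to the C9 alkenyl triflate, a coupling precedented for triflates flanked by a quaternary carbon and a vinylic methyl group such as 2,6,6-trimethylcyclohexenyl triflate.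

Step 8
Reactants: 13 2-methyl-2-{2-[(4aS,8aS)-2,5,5,8a-tetramethyl-4a,5,6,7,8,8a-hexahydronaphthalen-1-yl]ethyl}-1,3-dioxolane
Product: 14 4-[(4aS,8aS)-2,5,5,8a-tetramethyl-4a,5,6,7,8,8a-hexahydronaphthalen-1-yl]butan-2-one
Conditions: pyridinium p-toluenesulfonate (cat.), acetone/H2O, 50 °C
Reagents that add atoms: water, O
Why: Acid-catalysed acetal hydrolysis of the dioxolane, with an acid weak enough to spare the homoannular diene.

Step 9
Reactants: 15 (diethoxyphosphoryl)acetic acid; 16 2-(trimethylsilyl)ethanol
Product: 17 2-(trimethylsilyl)ethyl (diethoxyphosphoryl)acetate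
Conditions: N,N'-dicyclohexylcarbodiimide, DMAP (cat.), CH2Cl2, 0 °C → rt
Reagents that add atoms: none
Why: Steglich esterification (carbodiimide activation with DMAP as acyl-transfer catalyst) gives the phosphonate with an ester that can later be removed by fluoride.

Step 10
Reactants: 14 4-[(4aS,8aS)-2,5,5,8a-tetramethyl-4a,5,6,7,8,8a-hexahydronaphthalen-1-yl]butan-2-one; 17 2-(trimethylsilyl)ethyl (diethoxyphosphoryl)acetate
Product: 18 2-(trimethylsilyl)ethyl (13E)-labda-6,8,13-trien-15-oate
Conditions: 17, NaH, THF, 0 °C; then 14, rt → 50 °C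
Reagents that add atoms: none
Why: Horner–Wadsworth–Emmons olefination of the methyl ketone, in which reversible addition of the stabilised phosphonate anion favours the 13E enoate; the minor 13Z isomer would be removed by chromatography.

Step 11
Reactants: 18 2-(trimethylsilyl)ethyl (13E)-labda-6,8,13-trien-15-oate
Product: 19 2-(trimethylsilyl)ethyl (13E)-6α,7α-dihydroxylabda-8,13-dien-15-oate
Conditions: OsO4 (cat.), N-methylmorpholine N-oxide, acetone/H2O, 0 °C → rt
Reagents that add atoms: N-methylmorpholine N-oxide, C[N+]1([O-])CCOCC1; water, O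
Why: Upjohn dihydroxylation, in which OsO4 adds to the cis-disubstituted C6=C7 bond of the diene faster than to the tetrasubstituted C8=C9 bond or the electron-poor enoate, and from the α face because the β face is covered by the axial methyls on C10 and C4, which gives the 6α,7α-diol and sets C7.

Step 12
Reactants: 19 2-(trimethylsilyl)ethyl (13E)-6α,7α-dihydroxylabda-8,13-dien-15-oate
Product: 20 2-(trimethylsilyl)ethyl (13E)-6α-hydroxy-7α-(3-methylbutanoyloxy)labda-8,13-dien-15-oate
Conditions: 3-methylbutanoyl chloride (1.1 equiv), pyridine, CH2Cl2, −20 → 0 °C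
Reagents that add atoms: 3-methylbutanoyl chloride, CC(C)CC(Cl)=O
Why: Regioselective O-acylation, in which the allylic pseudo-axial 7α-hydroxyl reacts first because the equatorial 6α-hydroxyl is screened by the neighbouring C4 gem-dimethyl group, as is known for 6α-hydroxylabdanes that resist acylation.

Step 13
Reactants: 20 2-(trimethylsilyl)ethyl (13E)-6α-hydroxy-7α-(3-methylbutanoyloxy)labda-8,13-dien-15-oate
Product: 21 2-(trimethylsilyl)ethyl (13E)-7α-(3-methylbutanoyloxy)-6-oxolabda-8,13-dien-15-oate
Conditions: Dess–Martin periodinane, pyridine, CH2Cl2, 0 °C → rt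
Reagents that add atoms: none
Why: Dess–Martin oxidation of the remaining secondary alcohol to the 6-ketone under buffered, non-basic conditions that neither epimerise the α-acyloxy centre C7 nor move the C8=C9 bond into conjugation.

Step 14
Reactants: 21 2-(trimethylsilyl)ethyl (13E)-7α-(3-methylbutanoyloxy)-6-oxolabda-8,13-dien-15-oate
Product: 22 2-(trimethylsilyl)ethyl (13E)-6β-hydroxy-7α-(3-methylbutanoyloxy)labda-8,13-dien-15-oate
Conditions: NaBH4, CeCl3·7H2O, MeOH, −40 °C
Reagents that add atoms: none
Why: Luche reduction, in which hydride attacks the C6 carbonyl from the α face because the β face carries the two syn-axial methyls on C10 and C4, giving the axial 6β-alcohol and setting C6; the trans-diaxial relation to the 7α-ester prevents acyl migration and CeCl3 suppresses enolisation toward C7.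

Step 15
Reactants: 22 2-(trimethylsilyl)ethyl (13E)-6β-hydroxy-7α-(3-methylbutanoyloxy)labda-8,13-dien-15-oate
Product: 23 2-(trimethylsilyl)ethyl (13E)-6β-acetoxy-7α-(3-methylbutanoyloxy)labda-8,13-dien-15-oate
Conditions: Ac2O, DMAP, Et3N, CH2Cl2, 40 °C
Reagents that add atoms: acetic anhydride, CC(=O)OC(C)=O
Why: DMAP-catalysed acylation (Steglich–Höfle type) through the acetylpyridinium ion drives acetylation of the hindered axial 6β-hydroxyl.

Step 16
Reactants: 23 2-(trimethylsilyl)ethyl (13E)-6β-acetoxy-7α-(3-methylbutanoyloxy)labda-8,13-dien-15-oate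
Product: 24 (13E)-6β-acetoxy-7α-(3-methylbutanoyloxy)labda-8,13-dien-15-oic acid (5S,6S,7S,10S; the target)
Conditions: Bu4NF, THF, 0 °C → rt; then dilute aq. HCl
Reagents that add atoms: none
Why: Fluoride-induced β-elimination of the 2-(trimethylsilyl)ethyl ester (loss of ethene and fluorotrimethylsilane) frees the carboxylic acid without touching the acetate or the 3-methylbutanoate, which have no free hydroxyl neighbour to migrate to.

**Compound list**

1 | (R)-(−)-carvone, (5R)-2-methyl-5-(prop-1-en-2-yl)cyclohex-2-en-1-one | CC(=C)[C@@H]1CC=C(C)C(=O)C1 | starting material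
2 | (5R)-2,6-dimethyl-5-(prop-1-en-2-yl)cyclohex-2-en-1-one (6-methylcarvone, both C6 epimers) | CC(=C)[C@@H]1CC=C(C)C(=O)C1C | intermediate
3 | (5S,6R)-6-(hydroxymethyl)-2,6-dimethyl-5-(prop-1-en-2-yl)cyclohex-2-en-1-one (hydroxymethyl trans to isopropenyl) | C1C=C(C)C(=O)[C@@](C)(CO)[C@@H]1C(C)=C | intermediate
4 | (1R,6S)-1,3-dimethyl-2-oxo-6-(prop-1-en-2-yl)cyclohex-3-ene-1-carbaldehyde | C1C=C(C)C(=O)[C@@](C)(C=O)[C@@H]1C(C)=C | intermediate
5 | triphenyl(vinyl)phosphonium bromide | C=C[P+](c1ccccc1)(c1ccccc1)c1ccccc1.[Br-] | starting material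
6 | {3-[(1S,6R)-6-formyl-4,6-dimethyl-5-oxocyclohex-3-en-1-yl]-3-methylbutyl}triphenylphosphonium bromide | C1C=C(C)C(=O)[C@@](C)(C=O)[C@@H]1C(C)(C)CC[P+](c1ccccc1)(c1ccccc1)c1ccccc1.[Br-] | intermediate
7 | (4aS,8aS)-2,5,5,8a-tetramethyl-4a,5,6,8a-tetrahydronaphthalen-1(4H)-one | C1C=C(C)C(=O)[C@@]2(C)C=CCC(C)(C)[C@H]12 | intermediate
8 | (4aS,8aS)-2,5,5,8a-tetramethyl-4a,5,6,7,8,8a-hexahydronaphthalen-1(4H)-one | C1C=C(C)C(=O)[C@@]2(C)CCCC(C)(C)[C@H]12 | intermediate
9 | (4aS,8aS)-2,5,5,8a-tetramethyl-4a,5,6,7,8,8a-hexahydronaphthalen-1-yl trifluoromethanesulfonate | C1=CC(C)=C(OS(=O)(=O)C(F)(F)F)[C@@]2(C)CCCC(C)(C)[C@H]12 | intermediate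
10 | 2-methyl-2-vinyl-1,3-dioxolane | C=CC1(C)OCCO1 | starting material
11 | 9-borabicyclo[3.3.1]nonane (9-BBN) | B1C2CCCC1CCC2 | starting material
12 | 9-[2-(2-methyl-1,3-dioxolan-2-yl)ethyl]-9-borabicyclo[3.3.1]nonane | CC1(CCB2C3CCCC2CCC3)OCCO1 | intermediate
13 | 2-methyl-2-{2-[(4aS,8aS)-2,5,5,8a-tetramethyl-4a,5,6,7,8,8a-hexahydronaphthalen-1-yl]ethyl}-1,3-dioxolane | C1=CC(C)=C(CCC3(C)OCCO3)[C@@]2(C)CCCC(C)(C)[C@H]12 | intermediate
14 | 4-[(4aS,8aS)-2,5,5,8a-tetramethyl-4a,5,6,7,8,8a-hexahydronaphthalen-1-yl]butan-2-one | C1=CC(C)=C(CCC(C)=O)[C@@]2(C)CCCC(C)(C)[C@H]12 | intermediate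
15 | (diethoxyphosphoryl)acetic acid | OC(=O)CP(=O)(OCC)OCC | starting material
16 | 2-(trimethylsilyl)ethanol | OCC[Si](C)(C)C | starting material
17 | 2-(trimethylsilyl)ethyl (diethoxyphosphoryl)acetate | CCOP(=O)(OCC)CC(=O)OCC[Si](C)(C)C | intermediate
18 | 2-(trimethylsilyl)ethyl (13E)-labda-6,8,13-trien-15-oate | C1=CC(C)=C(CC/C(C)=C/C(=O)OCC[Si](C)(C)C)[C@@]2(C)CCCC(C)(C)[C@H]12 | intermediate
19 | 2-(trimethylsilyl)ethyl (13E)-6α,7α-dihydroxylabda-8,13-dien-15-oate | O[C@H]1[C@@H](O)C(C)=C(CC/C(C)=C/C(=O)OCC[Si](C)(C)C)[C@@]2(C)CCCC(C)(C)[C@H]12 | intermediate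
20 | 2-(trimethylsilyl)ethyl (13E)-6α-hydroxy-7α-(3-methylbutanoyloxy)labda-8,13-dien-15-oate | O[C@H]1[C@@H](OC(=O)CC(C)C)C(C)=C(CC/C(C)=C/C(=O)OCC[Si](C)(C)C)[C@@]2(C)CCCC(C)(C)[C@H]12 | intermediate
21 | 2-(trimethylsilyl)ethyl (13E)-7α-(3-methylbutanoyloxy)-6-oxolabda-8,13-dien-15-oate | O=C1[C@@H](OC(=O)CC(C)C)C(C)=C(CC/C(C)=C/C(=O)OCC[Si](C)(C)C)[C@@]2(C)CCCC(C)(C)[C@H]12 | intermediate
22 | 2-(trimethylsilyl)ethyl (13E)-6β-hydroxy-7α-(3-methylbutanoyloxy)labda-8,13-dien-15-oate | O[C@@H]1[C@@H](OC(=O)CC(C)C)C(C)=C(CC/C(C)=C/C(=O)OCC[Si](C)(C)C)[C@@]2(C)CCCC(C)(C)[C@H]12 | intermediate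
23 | 2-(trimethylsilyl)ethyl (13E)-6β-acetoxy-7α-(3-methylbutanoyloxy)labda-8,13-dien-15-oate | CC(=O)O[C@@H]1[C@@H](OC(=O)CC(C)C)C(C)=C(CC/C(C)=C/C(=O)OCC[Si](C)(C)C)[C@@]2(C)CCCC(C)(C)[C@H]12 | intermediate
24 | (13E)-6β-acetoxy-7α-(3-methylbutanoyloxy)labda-8,13-dien-15-oic acid, (5S,6S,7S,10S) | CC(=O)O[C@@H]1[C@@H](OC(=O)CC(C)C)C(C)=C(CC/C(C)=C/C(=O)O)[C@@]2(C)CCCC(C)(C)[C@H]12 | target

**Step count**

Total step count: 16. Longest linear sequence: 15 steps (steps 1–8 and 10–16, from (R)-carvone); step 9 is a one-step side branch.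

**Steps most likely to fail**

Step 4 (proposed new method). The tertiary radical may be quenched by hydrogen-atom transfer before it adds to the phosphonium salt (net hydrogenation of the isopropenyl group), or the silane may reduce the aldehyde before the ylide is formed. The fallback uses only known chemistry, makes the C4 radical in another way and closes the same C1=C2 bond by metathesis; it sets out from 4 and comes back at 7. Wittig methylenation of the aldehyde of 4 (Ph3P=CH2, THF, 0 °C) should give 6-methyl-6-vinylcarvone F1. Markovnikov addition of HBr (HBr in AcOH, 0 °C) to its isopropenyl group should give the tertiary bromide F2. Keck radical allylation (allyltributylstannane, AIBN, benzene, 80 °C) should then give the 1,1-dimethylbut-3-enyl ketone F3. Ring-closing metathesis between the C10 vinyl group and the allyl group with the second-generation Grubbs catalyst RuCl2(=CHPh)(PCy3)(H2IMes) in CH2Cl2 at 40 °C should give 7.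

Step 7. Oxidative addition and transmetalation may be slow at the triflate, which is flanked by the quaternary C10 and the C8 methyl group, so that hydrolysis of the triflate and protodeboronation of the alkylborane take over. The fallback replaces the cross-coupling by carbonyl addition and transposition; it sets out from 8 and comes back at 13. Addition of [2-(2-methyl-1,3-dioxolan-2-yl)ethyl]magnesium bromide with CeCl3 (THF, −78 °C) to the C9 carbonyl of 8 should give the tertiary allylic alcohol F4. Dauben–Babler oxidative 1,3-transposition with pyridinium chlorochromate, [C5H5NH][CrO3Cl], buffered with NaOAc in CH2Cl2 should give the 7-oxo-8-ene enone F5. Kinetic enolisation toward C6 and triflation (LiN(SiMe3)2, THF, −78 °C; PhNTf2) should give the dienyl triflate F6. Reduction of the triflate with Pd(OAc)2, PPh3, HCO2H and Bu3N in DMF at 60 °C should give 13.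

Step 12. The two hydroxyls may not be told apart well enough, or the acyl group may migrate from O7 to O6 under the basic conditions. The fallback places the ester by stereoelectronic control through a cyclic orthoester; it sets out from 19 and comes back at 20. Pinner reaction of commercial 3-methylbutanenitrile (HCl, MeOH, 0 °C) should give methyl 3-methylbutanimidate hydrochloride F7, and its methanolysis should give 1,1,1-trimethoxy-3-methylbutane F8. Acid-catalysed exchange of F8 with diol 19 (camphorsulfonic acid cat., CH2Cl2) should give the cyclic 6α,7α-orthoester F9. Hydrolysis of F9 in aqueous acetic acid should open the dioxolanylium ion to the axial ester and the equatorial alcohol, which is 20.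

Further compounds
F1 | step 4 | 6-methyl-6-vinylcarvone, 2,6-dimethyl-5-(prop-1-en-2-yl)-6-vinylcyclohex-2-en-1-one (vinyl trans to isopropenyl) | C1C=C(C)C(=O)[C@@](C)(C=C)[C@@H]1C(C)=C
F2 | step 4 | 5-(2-bromopropan-2-yl)-2,6-dimethyl-6-vinylcyclohex-2-en-1-one (vinyl trans to the bromoalkyl group) | C1C=C(C)C(=O)[C@@](C)(C=C)[C@@H]1C(C)(C)Br
F3 | step 4 | 2,6-dimethyl-5-(2-methylpent-4-en-2-yl)-6-vinylcyclohex-2-en-1-one (vinyl trans to the alkenyl arm) | C1C=C(C)C(=O)[C@@](C)(C=C)[C@@H]1C(C)(C)CC=C
F4 | step 7 | (4aS,8aS)-2,5,5,8a-tetramethyl-1-[2-(2-methyl-1,3-dioxolan-2-yl)ethyl]-1,4,4a,5,6,7,8,8a-octahydronaphthalen-1-ol (either C1 epimer) | C1C=C(C)C(O)(CCC3(C)OCCO3)[C@@]2(C)CCCC(C)(C)[C@H]12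
F5 | step 7 | (4aS,8aS)-3,4a,8,8-tetramethyl-4-[2-(2-methyl-1,3-dioxolan-2-yl)ethyl]-4a,5,6,7,8,8a-hexahydronaphthalen-2(1H)-one | C1C(=O)C(C)=C(CCC3(C)OCCO3)[C@@]2(C)CCCC(C)(C)[C@H]12
F6 | step 7 | (4aS,8aS)-3,4a,8,8-tetramethyl-4-[2-(2-methyl-1,3-dioxolan-2-yl)ethyl]-4a,5,6,7,8,8a-hexahydronaphthalen-2-yl trifluoromethanesulfonate | C1=C(OS(=O)(=O)C(F)(F)F)C(C)=C(CCC3(C)OCCO3)[C@@]2(C)CCCC(C)(C)[C@H]12
F7 | step 12 | methyl 3-methylbutanimidate hydrochloride | COC(=[NH2+])CC(C)C.[Cl-]
F8 | step 12 | 1,1,1-trimethoxy-3-methylbutane (trimethyl orthoisovalerate) | COC(CC(C)C)(OC)OC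
F9 | step 12 | 2-(trimethylsilyl)ethyl (13E)-6α,7α-[(1-methoxy-3-methylbutylidene)dioxy]labda-8,13-dien-15-oate (cyclic orthoester, either configuration at the orthoester carbon) | COC1(CC(C)C)O[C@H]2[C@@H](O1)C(C)=C(CC/C(C)=C/C(=O)OCC[Si](C)(C)C)[C@@]3(C)CCCC(C)(C)[C@H]23
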